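**Retrosynthetic overview**
1. Numbering: cyclohexane C1 (bears the side chain), C2 (CH2), C3 (Cl), C4 (CH3, OH), C5 (O-angeloyl), C6 (OH); side chain C7(=C14H2)–C8(O-angeloyl)–C9–C10/C11 (oxirane). The enabling feature is the array C6(OH)–C1(H)–C7(=C14H2): a ring carbinol next to a ring CH that carries an exocyclic 1,1-disubstituted alkene. This is the retron of a carbonyl-ene reaction, and the C4 hydroxyl lies syn-axial to the C6 oxygen.
2. Disconnecting C1–C6 (retro carbonyl-ene) shows the target to be an isomer of an acyclic (E)-6-enal (C6 = CHO, C1=C7 alkene, C14 = CH3). This enal already holds both angelates, the chlorohydrin and the oxirane.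
3. In the enal, the oxirane comes from a Shi epoxidation of C10=C11 and the two esters from one double angeloylation. C7–C13 are grown from a vinyl chlorohydrin by cross-metathesis (methacrolein), Keck allylation (C8) and cross-metathesis (2-methylbut-2-ene).
4. In the vinyl chlorohydrin, C3 and C4 come from Shi epoxidation of a Z-trisubstituted alkene followed by SN2 opening with chloride. The Z-alkene comes from a Wittig reaction of a chiral-pool α-alkoxy methyl ketone, which supplies C5.
5. Ring order: dioxolane (from the pool, temporary, removed in step 9); C3–C4 oxirane (temporary, closed in step 4, opened in step 5); C10–C11 oxirane (step 12); cyclohexane (step 15, last).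

Key step: step 15

Remark: angeloyl = (Z)-2-methylbut-2-enoyl; atom numbers in the text are those of line 1.

Step 1
Reactants: 1 methyl (4S)-2,2-dimethyl-1,3-dioxolane-4-carboxylate
Product: 2 (4S)-N-methoxy-N,2,2-trimethyl-1,3-dioxolane-4-carboxamide
Conditions: MeNH(OMe)·HCl, iPrMgCl, THF, −20 to 0 °C
Reagents that add atoms: N,O-dimethylhydroxylamine hydrochloride, CNOC.Cl
Why: Weinreb amide formation by aminolysis of the ester with the chloromagnesium amide made in situ, a mild acyl substitution that leaves the pool-derived centre C5 untouched.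

Step 2
Reactants: 2 (4S)-N-methoxy-N,2,2-trimethyl-1,3-dioxolane-4-carboxamide
Product: 3 1-[(4S)-2,2-dimethyl-1,3-dioxolan-4-yl]ethan-1-one
Conditions: MeMgBr, THF, −78 to 0 °C; aq. NH4Cl
Reagents that add atoms: methylmagnesium bromide, C[Mg]Br
Why: Weinreb ketone synthesis, in which the chelated tetrahedral adduct stops the addition at the ketone stage and the cold, short contact keeps the α-alkoxy centre C5 intact.

Step 3
Reactants: 3 1-[(4S)-2,2-dimethyl-1,3-dioxolan-4-yl]ethan-1-one; 4 (but-3-en-1-yl)triphenylphosphonium bromide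
Product: 6 (4R)-4-[(2Z)-hexa-2,5-dien-2-yl]-2,2-dimethyl-1,3-dioxolane, via butenylidene ylide 5 (not isolated)
Conditions: 4, NaN(SiMe3)2, THF, −78 to 0 °C; then 3, −78 °C to rt
Reagents that add atoms: none
Why: Wittig olefination of an α-alkoxy methyl ketone with a non-stabilised, lithium-free ylide, a pairing known to place the new chain cis to the alkoxy-bearing carbon and so to give the Z-trisubstituted C3=C4 alkene, while the low temperature limits enolisation at C5.

Step 4
Reactants: 6 (4R)-4-[(2Z)-hexa-2,5-dien-2-yl]-2,2-dimethyl-1,3-dioxolane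
Product: 7 (4S)-2,2-dimethyl-4-[(2R,3R)-2-methyl-3-(prop-2-en-1-yl)oxiran-2-yl]-1,3-dioxolane
Conditions: D-fructose-derived Shi ketone (1,2:4,5-di-O-isopropylidene-β-D-erythro-hexo-2,3-diulo-2,6-pyranose, 0.3 equiv), KHSO5 (as 2KHSO5·KHSO4·K2SO4), K2CO3, Bu4NHSO4, MeCN–CH2(OMe)2, aq. Na2B4O7/Na2H2EDTA buffer (pH 10.5), 0 °C
Reagents that add atoms: potassium peroxymonosulfate, [K+].[O-]S(=O)(=O)OO
Why: Shi asymmetric epoxidation, in which the chiral dioxirane attacks only the electron-rich trisubstituted alkene (the monosubstituted vinyl group is inert) in the spiro mode to give the 3R,4R oxirane, the same face that allylic 1,3-strain favours (C5–H in the alkene plane, attack anti to the C5–O bond), so reagent and substrate should be matched.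

Step 5
Reactants: 7 (4S)-2,2-dimethyl-4-[(2R,3R)-2-methyl-3-(prop-2-en-1-yl)oxiran-2-yl]-1,3-dioxolane
Product: 8 (2S,3S)-3-chloro-2-[(4S)-2,2-dimethyl-1,3-dioxolan-4-yl]hex-5-en-2-ol
Conditions: LiCl (excess), AcOH, THF, rt
Reagents that add atoms: lithium chloride, [Li+].[Cl-]
Why: Halohydrin synthesis by weak-acid-assisted SN2 opening of an epoxide with a lithium halide, in which chloride should attack the secondary C3 with inversion (3S) because C4 is fully substituted and its cationic character is damped by the adjacent dioxolane oxygens, leaving the C4–O bond (4S) untouched.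

Step 6
Reactants: 8 (2S,3S)-3-chloro-2-[(4S)-2,2-dimethyl-1,3-dioxolan-4-yl]hex-5-en-2-ol; 9 methacrolein (2-methylprop-2-enal)
Product: 10 (2E,5S,6S)-5-chloro-6-[(4S)-2,2-dimethyl-1,3-dioxolan-4-yl]-6-hydroxy-2-methylhept-2-enal
Conditions: 9 (5 equiv), second-generation Hoveyda–Grubbs catalyst RuCl2(H2IMes)(=CH-C6H4-2-OiPr) (5 mol %), CH2Cl2, 40 °C
Reagents that add atoms: none
Why: Olefin cross-metathesis of a terminal alkene with methacrolein, a pairing known to give the E-2-methyl-2-enal selectively (C8 trans to C2), with chloride, tertiary alcohol and acetonide inert to the ruthenium carbene.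

Step 7
Reactants: 10 (2E,5S,6S)-5-chloro-6-[(4S)-2,2-dimethyl-1,3-dioxolan-4-yl]-6-hydroxy-2-methylhept-2-enal
Product: 11 (2S,3S,5E,7S)-3-chloro-2-[(4S)-2,2-dimethyl-1,3-dioxolan-4-yl]-6-methyldeca-5,9-diene-2,7-diol
Conditions: (S)-BINOL (20 mol %), Ti(OiPr)4 (10 mol %), 4 Å molecular sieves, CH2Cl2; then 10, allylSnBu3, −20 °C; aq. NaHCO3
Reagents that add atoms: allyltributylstannane, C=CC[Sn](CCCC)(CCCC)CCCC
Why: Keck asymmetric allylation, precedented for 2-methyl-2-enals, in which the (S)-BINOL–titanium Lewis acid exposes one face of the aldehyde and should set 8S by catalyst control, the hindered tertiary hydroxyl being no better a ligand than the isopropanol already present.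

Step 8
Reactants: 11 (2S,3S,5E,7S)-3-chloro-2-[(4S)-2,2-dimethyl-1,3-dioxolan-4-yl]-6-methyldeca-5,9-diene-2,7-diol
Product: 12 (2S,3S,5E,7S)-3-chloro-2-[(4S)-2,2-dimethyl-1,3-dioxolan-4-yl]-6,10-dimethylundeca-5,9-diene-2,7-diol
Conditions: 2-methylbut-2-ene (co-solvent), second-generation Grubbs catalyst RuCl2(H2IMes)(PCy3)(=CHPh) (3 mol %), CH2Cl2, 40 °C, sealed
Reagents that add atoms: 2-methylbut-2-ene, CC=C(C)C
Why: Cross-metathesis with 2-methylbut-2-ene turns the monosubstituted vinyl group into the prenyl-type C10=C11 alkene, while the trisubstituted C1=C7 alkene does not take part.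

Step 9
Reactants: 12 (2S,3S,5E,7S)-3-chloro-2-[(4S)-2,2-dimethyl-1,3-dioxolan-4-yl]-6,10-dimethylundeca-5,9-diene-2,7-diol
Product: 13 (2S,3S,4S,6E,8S)-4-chloro-3,7,11-trimethyldodeca-6,10-diene-1,2,3,8-tetrol
Conditions: AcOH–H2O 4:1, 40 °C
Reagents that add atoms: none
Why: Acid-catalysed hydrolysis of a terminal acetonide, placed before any oxirane of the target exists, which the acid-stable (only base-labile) chlorohydrin tolerates and which touches no stereocentre.

Step 10
Reactants: 13 (2S,3S,4S,6E,8S)-4-chloro-3,7,11-trimethyldodeca-6,10-diene-1,2,3,8-tetrol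
Product: 14 (2S,3S,4S,6E,8S)-1-[(tert-butyldimethylsilyl)oxy]-4-chloro-3,7,11-trimethyldodeca-6,10-diene-2,3,8-triol
Conditions: TBSCl (1.05 equiv), imidazole, CH2Cl2, 0 °C
Reagents that add atoms: tert-butyldimethylsilyl chloride, CC(C)(C)[Si](C)(C)Cl
Why: Sterically controlled silylation, in which the bulky chlorosilane takes the only primary hydroxyl (O6) and imidazole is too weak a base to close the chlorohydrin.

Step 11
Reactants: 14 (2S,3S,4S,6E,8S)-1-[(tert-butyldimethylsilyl)oxy]-4-chloro-3,7,11-trimethyldodeca-6,10-diene-2,3,8-triol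
Product: 15 (2S,3S,4S,6E,8S)-1-[(tert-butyldimethylsilyl)oxy]-4-chloro-3-hydroxy-3,7,11-trimethyldodeca-6,10-diene-2,8-diyl bis[(Z)-2-methylbut-2-enoate]
Conditions: angelic acid, 2,4,6-trichlorobenzoyl chloride, Et3N, toluene, rt; filtration; then 14, toluene, 80 °C (no DMAP)
Reagents that add atoms: angelic acid [(Z)-2-methylbut-2-enoic acid], C/C=C(/C)C(=O)O
Why: Yamaguchi-type mixed-anhydride esterification run without a nucleophilic catalyst, a protocol chosen because it transfers the angeloyl group without Z-to-E isomerisation, acylates both secondary hydroxyls (O5, O8) in one operation, leaves the tertiary C4 hydroxyl free and, once the amine salt is filtered off, exposes the chlorohydrin to no base.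

Step 12
Reactants: 15 (2S,3S,4S,6E,8S)-1-[(tert-butyldimethylsilyl)oxy]-4-chloro-3-hydroxy-3,7,11-trimethyldodeca-6,10-diene-2,8-diyl bis[(Z)-2-methylbut-2-enoate]
Product: 16 (2S,3S,4S,6E,8S,10R)-1-[(tert-butyldimethylsilyl)oxy]-4-chloro-10,11-epoxy-3-hydroxy-3,7,11-trimethyldodec-6-ene-2,8-diyl bis[(Z)-2-methylbut-2-enoate]
Conditions: D-fructose-derived Shi ketone (2 equiv), KHSO5 (as 2KHSO5·KHSO4·K2SO4), NaHCO3 (pH 7.5–8), MeCN–aq. Na2H2EDTA, 0 °C
Reagents that add atoms: potassium peroxymonosulfate, [K+].[O-]S(=O)(=O)OO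
Why: Shi asymmetric epoxidation in its near-neutral variant, in which reagent control gives 10R, the prenyl-type C10=C11 alkene reacts ahead of C1=C7 (deactivated by the allylic ester and the homoallylic chloride) and of the electron-poor angelates, and the low pH and temperature keep the chlorohydrin from closing.

Step 13
Reactants: 16 (2S,3S,4S,6E,8S,10R)-1-[(tert-butyldimethylsilyl)oxy]-4-chloro-10,11-epoxy-3-hydroxy-3,7,11-trimethyldodec-6-ene-2,8-diyl bis[(Z)-2-methylbut-2-enoate]
Product: 17 (2S,3S,4S,6E,8S,10R)-4-chloro-10,11-epoxy-1,3-dihydroxy-3,7,11-trimethyldodec-6-ene-2,8-diyl bis[(Z)-2-methylbut-2-enoate]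
Conditions: HF·pyridine, excess pyridine, THF, 0 °C to rt; used at once
Reagents that add atoms: none
Why: Fluoride-mediated cleavage of a primary silyl ether in a pyridine-buffered medium, conditions under which trisubstituted oxiranes are known to survive and which are neither basic enough to close the chlorohydrin nor to drive the O5-to-O6 acyl shift.

Step 14
Reactants: 17 (2S,3S,4S,6E,8S,10R)-4-chloro-10,11-epoxy-1,3-dihydroxy-3,7,11-trimethyldodec-6-ene-2,8-diyl bis[(Z)-2-methylbut-2-enoate]
Product: 18 (2R,3S,4S,6E,8S,10R)-4-chloro-10,11-epoxy-3-hydroxy-3,7,11-trimethyl-1-oxododec-6-ene-2,8-diyl bis[(Z)-2-methylbut-2-enoate]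
Conditions: Dess–Martin periodinane, NaHCO3, CH2Cl2, 0 °C to rt
Reagents that add atoms: none
Why: Dess–Martin oxidation of the only oxidisable (primary) alcohol under buffered, non-basic conditions that should not epimerise the α-acyloxy centre C5 (the descriptor changes to 2R only through the priority rules) and leave the tertiary alcohol, oxirane and alkenes alone.

Step 15
Reactants: 18 (2R,3S,4S,6E,8S,10R)-4-chloro-10,11-epoxy-3-hydroxy-3,7,11-trimethyl-1-oxododec-6-ene-2,8-diyl bis[(Z)-2-methylbut-2-enoate]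
Product: 19 CNP0158207.1, (1R,3S,4S,5S,6S,8S,10R)-3-chloro-10,11-epoxy-4,6-dihydroxybisabol-7(14)-ene-5,8-diyl bis[(Z)-2-methylbut-2-enoate]
Conditions: degassed toluene (5 mM), 2,6-di-tert-butyl-4-methylphenol (0.1 equiv), silylated sealed tube, 110–130 °C
Reagents that add atoms: none
Why: Concerted intramolecular carbonyl-ene reaction: C1 of the C1=C7 alkene bonds to the aldehyde carbon C6 while one hydrogen of the C14 methyl group moves to the carbonyl oxygen through a six-membered cyclic transition state, so that the C1–C6 bond, the free C6 hydroxyl and the C7=C14 methylene arise together and 18 simply isomerises to 19. The closest known reaction type is the thermal cyclisation of citronellal to the isopulegols (a 6-enal with a trisubstituted alkene), here assisted by the electron-withdrawing α-acyloxy group, the fully substituted C4 in the tether and the internal hydrogen bond from the C4 hydroxyl to the carbonyl oxygen. The cyclohexane closes 6-exo-trig at the carbonyl group through a chair in which the C4 methyl, the C5 angelate and the C1 alkenyl chain are equatorial and C3–Cl, C4–OH and the carbonyl oxygen are axial. C6 (6S): the carbonyl oxygen is held axial and syn to O4 by that hydrogen bond, the alternative chair would set the C4 methyl 1,3-diaxial to it, and in the favoured chair the C5–O bond lies antiperiplanar to the forming bond, so O6 ends cis to O5 and O4. C1 (1R): in the E-alkene the C14 methyl is cis to the tether carbon C2, and only the chair with axial oxygen and equatorial alkenyl group brings this methyl within reach of the oxygen, which ties C1 to C6 as the cis pair. The step needs hydrogen transfer from C14 and not from C8–H (C8 is trans to the tether, out of reach in this chair, and its C–H is electron-poor), and it needs the oxirane, chlorohydrin and angelates to survive, which the absence of any acid, base or metal secures.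

**Compound list**
1 | methyl (4S)-2,2-dimethyl-1,3-dioxolane-4-carboxylate | COC(=O)[C@@H]1COC(C)(C)O1 | starting material
2 | (4S)-N-methoxy-N,2,2-trimethyl-1,3-dioxolane-4-carboxamide | CON(C)C(=O)[C@@H]1COC(C)(C)O1 | intermediate
3 | 1-[(4S)-2,2-dimethyl-1,3-dioxolan-4-yl]ethan-1-one | CC(=O)[C@@H]1COC(C)(C)O1 | intermediate
4 | (but-3-en-1-yl)triphenylphosphonium bromide | C=CCC[P+](c1ccccc1)(c1ccccc1)c1ccccc1.[Br-] | starting material
5 | (but-3-en-1-ylidene)triphenylphosphorane (ylide, not isolated) | C=CCC=P(c1ccccc1)(c1ccccc1)c1ccccc1 | intermediate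
6 | (4R)-4-[(2Z)-hexa-2,5-dien-2-yl]-2,2-dimethyl-1,3-dioxolane | C=CC/C=C(/C)[C@@H]1COC(C)(C)O1 | intermediate
7 | (4S)-2,2-dimethyl-4-[(2R,3R)-2-methyl-3-(prop-2-en-1-yl)oxiran-2-yl]-1,3-dioxolane | C=CC[C@H]1O[C@@]1(C)[C@@H]2COC(C)(C)O2 | intermediate
8 | (2S,3S)-3-chloro-2-[(4S)-2,2-dimethyl-1,3-dioxolan-4-yl]hex-5-en-2-ol | C=CC[C@H](Cl)[C@@](C)(O)[C@@H]1COC(C)(C)O1 | intermediate
9 | methacrolein | C=C(C)C=O | starting material
10 | (2E,5S,6S)-5-chloro-6-[(4S)-2,2-dimethyl-1,3-dioxolan-4-yl]-6-hydroxy-2-methylhept-2-enal | O=C/C(C)=C/C[C@H](Cl)[C@@](C)(O)[C@@H]1COC(C)(C)O1 | intermediate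
11 | (2S,3S,5E,7S)-3-chloro-2-[(4S)-2,2-dimethyl-1,3-dioxolan-4-yl]-6-methyldeca-5,9-diene-2,7-diol | C=CC[C@H](O)/C(C)=C/C[C@H](Cl)[C@@](C)(O)[C@@H]1COC(C)(C)O1 | intermediate
12 | (2S,3S,5E,7S)-3-chloro-2-[(4S)-2,2-dimethyl-1,3-dioxolan-4-yl]-6,10-dimethylundeca-5,9-diene-2,7-diol | CC(C)=CC[C@H](O)/C(C)=C/C[C@H](Cl)[C@@](C)(O)[C@@H]1COC(C)(C)O1 | intermediate
13 | (2S,3S,4S,6E,8S)-4-chloro-3,7,11-trimethyldodeca-6,10-diene-1,2,3,8-tetrol | CC(C)=CC[C@H](O)/C(C)=C/C[C@H](Cl)[C@@](C)(O)[C@@H](O)CO | intermediate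
14 | (2S,3S,4S,6E,8S)-1-[(tert-butyldimethylsilyl)oxy]-4-chloro-3,7,11-trimethyldodeca-6,10-diene-2,3,8-triol | CC(C)=CC[C@H](O)/C(C)=C/C[C@H](Cl)[C@@](C)(O)[C@@H](O)CO[Si](C)(C)C(C)(C)C | intermediate
15 | O5,O8-bis-angelate of 14 | CC(C)=CC[C@H](OC(=O)/C(C)=C\C)/C(C)=C/C[C@H](Cl)[C@@](C)(O)[C@@H](OC(=O)/C(C)=C\C)CO[Si](C)(C)C(C)(C)C | intermediate
16 | (10R)-10,11-epoxide of 15 | CC1(C)O[C@@H]1C[C@H](OC(=O)/C(C)=C\C)/C(C)=C/C[C@H](Cl)[C@@](C)(O)[C@@H](OC(=O)/C(C)=C\C)CO[Si](C)(C)C(C)(C)C | intermediate
17 | primary alcohol (C6–OH) from 16 | CC1(C)O[C@@H]1C[C@H](OC(=O)/C(C)=C\C)/C(C)=C/C[C@H](Cl)[C@@](C)(O)[C@@H](OC(=O)/C(C)=C\C)CO | intermediate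
18 | acyclic aldehyde (C6 = CHO), isomer of the target | CC1(C)O[C@@H]1C[C@H](OC(=O)/C(C)=C\C)/C(C)=C/C[C@H](Cl)[C@@](C)(O)[C@@H](OC(=O)/C(C)=C\C)C=O | intermediate
19 | CNP0158207.1 | C=C([C@H](C[C@H]1OC1(C)C)OC(=O)/C(C)=C\C)[C@H]1C[C@H](Cl)[C@@](C)(O)[C@@H](OC(=O)/C(C)=C\C)[C@H]1O | target

Total step count: 15. Longest linear sequence: 15 steps (from 1).

**Steps most likely to fail**

Step 15. The uncatalysed closure may be too slow at temperatures that 18 tolerates. Retro-aldol cleavage of the C4–C5 bond, acyl shift from O5, or slow decay of the oxirane could then outrun ring formation.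
- The fallback replaces thermal activation by a Lewis acid that is covalently anchored to the substrate. It sets out from 18 and returns at 19.
- Aldehyde 18 would be treated in CH2Cl2 at −78 °C with one equivalent of Me2AlCl.
- The C4 hydroxyl cleaves one Al–CH3 bond and gives the chloro(methyl)aluminium C4-alkoxide of 18 F1.
- In this alkoxide the metal is tied to O4 and can reach only the C6 carbonyl oxygen. The resulting six-membered chelate has the same syn-axial O4/O6 arrangement as the thermal chair. Acceleration is thus delivered to the aldehyde and not to the distant oxirane.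
- Ene closure between −78 and −20 °C, with protonolysis of the second Al–CH3 bond by the new C6 hydroxyl, would give the cyclic chloroaluminium O4,O6-dialkoxide of 19 F2.
- Work-up with aqueous KNaC4H4O6 would release 19.

Step 5. Chloride attack may leak to the tertiary C4 through a more SN1-like opening, or acetate may compete as the nucleophile.
- The fallback changes from an external nucleophile on the acetonide to hydroxyl-directed delivery. It sets out from 6 and returns at 8.
- The acetonide of 6 would first be hydrolysed (AcOH–H2O) to (2R,3Z)-3-methylhepta-3,6-diene-1,2-diol F3.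
- Shi epoxidation with the same D-fructose-derived ketone would give (1S)-1-[(2S,3R)-2-methyl-3-(prop-2-en-1-yl)oxiran-2-yl]ethane-1,2-diol F4.
- ClTi(OiPr)3 in CH2Cl2 would bind the free C5 hydroxyl. As is well established for 2,3-epoxy alcohols, it would then deliver chloride to the distal carbon C3 with inversion, giving (2S,3S,4S)-4-chloro-3-methylhept-6-ene-1,2,3-triol F5.
- Kinetic acetonide formation at the terminal diol (2,2-dimethoxypropane, pyridinium p-toluenesulfonate) would give 8.

Step 12. Even in the near-neutral medium the chlorohydrin may lose HCl by closure of O4 onto C3. The large ketone loading needed at low pH may also bring over-oxidation at C1=C7.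
- The fallback masks the tertiary hydroxyl so that the catalytic high-pH protocol of step 4 can be used. It sets out from 15 and returns at 17.
- Treatment of 15 with Et3SiOTf and 2,6-lutidine (CH2Cl2, −78 to 0 °C) would give the C4 triethylsilyl ether of 15 F6.
- Catalytic Shi epoxidation at pH 10.5 would give the C4 triethylsilyl ether of 16 F7.
- The HF·pyridine treatment of step 13 would remove both silyl groups at once to give 17, so the step count rises by only one.

**Further compounds**
F1 | step 15 | chloro(methyl)aluminium C4-alkoxide of 18 | CC1(C)O[C@@H]1C[C@H](OC(=O)/C(C)=C\C)/C(C)=C/C[C@H](Cl)[C@@](C)(O[Al](C)Cl)[C@@H](OC(=O)/C(C)=C\C)C=O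
F2 | step 15 | cyclic chloroaluminium O4,O6-dialkoxide of 19 | C=C([C@H](C[C@H]1OC1(C)C)OC(=O)/C(C)=C\C)[C@H]1C[C@H](Cl)[C@@](C)(O2)[C@@H](OC(=O)/C(C)=C\C)[C@H]1O[Al]2Cl
F3 | step 5 | (2R,3Z)-3-methylhepta-3,6-diene-1,2-diol | C=CC/C=C(/C)[C@@H](O)CO
F4 | step 5 | (1S)-1-[(2S,3R)-2-methyl-3-(prop-2-en-1-yl)oxiran-2-yl]ethane-1,2-diol | C=CC[C@H]1O[C@@]1(C)[C@@H](O)CO
F5 | step 5 | (2S,3S,4S)-4-chloro-3-methylhept-6-ene-1,2,3-triol | C=CC[C@H](Cl)[C@@](C)(O)[C@@H](O)CO
F6 | step 12 | C4 triethylsilyl ether of 15 | CC(C)=CC[C@H](OC(=O)/C(C)=C\C)/C(C)=C/C[C@H](Cl)[C@@](C)(O[Si](CC)(CC)CC)[C@@H](OC(=O)/C(C)=C\C)CO[Si](C)(C)C(C)(C)C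
F7 | step 12 | C4 triethylsilyl ether of 16 | CC1(C)O[C@@H]1C[C@H](OC(=O)/C(C)=C\C)/C(C)=C/C[C@H](Cl)[C@@](C)(O[Si](CC)(CC)CC)[C@@H](OC(=O)/C(C)=C\C)CO[Si](C)(C)C(C)(C)C
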